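A direct plan would take the natural flavone diosmetin A1 and only decorate its finished core.
It would brominate C6 and C8 to give 6,8-dibromodiosmetin A2, exchange both bromides for methoxide with copper to give acerosin A3, and place the 2'-OH by an Elbs-type persulfate oxidation through the potassium aryl sulfate A4, whose acid hydrolysis would give the target.
- The persulfate C–H oxygenation of acerosin A3 to the aryl sulfate A4 would be the weakest step: such oxidations stop at low conversion, the preference for C6' of ring B over oxidation of the doubly phenolic ring A would rest on untested reasoning, and the step would come last.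
- The copper-mediated methanolysis of the dibromide A2 would run in hot methoxide on C–Br bonds flanked by phenolates, in a molecule that contains a base-sensitive pyranone; sluggish coupling and hydrodebromination would be expected.
- The plan as a whole would form no C–C bond: from diosmetin A1 onward it would be a linear run of C–H to C–O changes on a purchased core, without convergence and steered only by innate reactivity.

**Retrosynthetic overview of the new route**

- Ring C is cut at three bonds at once (C4a–C4, C4–C3, O1–C2), giving a ring A aryl iodide, carbon monoxide as C4, and a ring B arylacetylene that carries C2 and C3.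
- The feature used is the symmetry of ring A about the C4a···C7 axis (C5–OH/C8a–O1 and C6–OMe/C8–OMe are pairwise equivalent), so the ring A partner is a symmetric iodo-phloroglucinol triacetate and no phenol has to be told apart.
- Rings A and B are bought as benzenes with all their oxygens in place; ring C is formed last, in the key step.
- The 2',5'-oxygens come from methoxyhydroquinone, so no late C–H oxidation is needed, and the two methoxy groups of ring A are made on a simple benzyl-protected arene before any heterocycle exists.

Key step: step 8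

Remark: the target is achiral, so no step has to control configuration; 1,3,5-tris(benzyloxy)benzene and 2-methoxyhydroquinone are taken as purchasable.

**Route**

Step 1
Reactants: 1 1,3,5-tris(benzyloxy)benzene
Product: 2 1,3,5-tris(benzyloxy)-2,4-dibromobenzene
Conditions: NBS (2.0 equiv), CH2Cl2, −20 to 0 °C, dark
Reagents that add atoms: N-bromosuccinimide, O=C1CCC(=O)N1Br
Why: Electrophilic aromatic bromination, in which each ring C–H is ortho/para to three alkoxy groups and each bromine lowers the reactivity enough that two equivalents of NBS in the dark should stop at the dibromide without touching the benzylic positions.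

Step 2
Reactants: 2 1,3,5-tris(benzyloxy)-2,4-dibromobenzene
Product: 3 1,3,5-tris(benzyloxy)-2,4-dimethoxybenzene
Conditions: NaOMe (30% in MeOH, 10 equiv), CuBr (0.3 equiv), DMF, Ar, 110 °C
Reagents that add atoms: sodium methoxide, [Na+].[O-]C
Why: Ullmann-type copper-mediated methanolysis of aryl bromides, well known for bromo(polyalkoxy)benzenes, in which a monovalent copper methoxide exchanges each bromide, and the arene has no free phenol, carbonyl or heterocycle, so only the benzyl ethers must survive the hot alkoxide.

Step 3
Reactants: 3 1,3,5-tris(benzyloxy)-2,4-dimethoxybenzene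
Product: 4 2,4-dimethoxybenzene-1,3,5-triol
Conditions: H2 (1 atm), Pd/C (10 wt %), EtOAc/MeOH, rt; filtered under Ar and used at once
Reagents that add atoms: none
Why: Hydrogenolysis of the three benzyl aryl ethers over Pd/C leaves the methyl ethers untouched and should give the symmetric, air-sensitive triol.

Step 4
Reactants: 4 2,4-dimethoxybenzene-1,3,5-triol
Product: 6 2-iodo-4,6-dimethoxybenzene-1,3,5-triyl triacetate, via iodotriol 5 (not isolated)
Conditions: NIS (1.0 equiv), MeCN, −20 °C, dark, Ar; then Ac2O (5 equiv), pyridine, DMAP (cat.), 0 °C to rt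
Reagents that add atoms: N-iodosuccinimide, O=C1CCC(=O)N1I; acetic anhydride, CC(=O)OC(C)=O
Why: Electrophilic iodination can only occur at the single ring C–H, which is ortho/para to three hydroxy groups, and exhaustive O-acetylation in the same flask should turn the sensitive iodotriol into a stable triacetate whose more electron-poor C–I bond is better suited to oxidative addition.

Step 5
Reactants: 7 2-methoxybenzene-1,4-diol (methoxyhydroquinone)
Product: 8 2-methoxy-1,4-bis(methoxymethoxy)benzene
Conditions: MOMCl (2.5 equiv), i-Pr2NEt (3 equiv), CH2Cl2, Ar, 0 °C to rt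
Reagents that add atoms: chloromethyl methyl ether, COCCl
Why: Williamson-type O-alkylation of both phenols gives the bis(MOM) ether, which masks the oxidisable hydroquinone and later keeps the 2'-oxygen from attacking the alkyne.

Step 6
Reactants: 8 2-methoxy-1,4-bis(methoxymethoxy)benzene
Product: 9 1-iodo-4-methoxy-2,5-bis(methoxymethoxy)benzene
Conditions: NIS (1.05 equiv), MeCN, 0 °C to rt, dark
Reagents that add atoms: N-iodosuccinimide, O=C1CCC(=O)N1I
Why: Electrophilic aromatic iodination of a 1,2,4-trialkoxybenzene should go to C5, the unhindered position para to the methoxy group and ortho to a MOM ether, as in 1,2,4-trimethoxybenzene, and neutral NIS spares the acetals.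

Step 7
Reactants: 9 1-iodo-4-methoxy-2,5-bis(methoxymethoxy)benzene
Product: 11 1-ethynyl-4-methoxy-2,5-bis(methoxymethoxy)benzene, via silylalkyne 10 (not isolated)
Conditions: PdCl2(PPh3)2 (2 mol %), CuI (4 mol %), ethynyltrimethylsilane (1.3 equiv), Et3N/THF, 50 °C; then K2CO3, MeOH, rt
Reagents that add atoms: ethynyltrimethylsilane, C#C[Si](C)(C)C
Why: Sonogashira coupling of the electron-rich aryl iodide with the silyl-protected acetylene, followed by methanolytic cleavage of the C–Si bond in the same flask, should give the terminal alkyne without touching the MOM ethers.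

Step 8
Reactants: 6 2-iodo-4,6-dimethoxybenzene-1,3,5-triyl triacetate; 11 1-ethynyl-4-methoxy-2,5-bis(methoxymethoxy)benzene
Product: 14 5,7-dihydroxy-6,8-dimethoxy-2-[4-methoxy-2,5-bis(methoxymethoxy)phenyl]-4H-chromen-4-one, via ynone triacetate 12 (not isolated), via enaminone 13 (not isolated)
Conditions: PdCl2(PPh3)2 (5 mol %), dppp (5 mol %), thiourea (5 mol %), CO (1 atm), Et2NH (10 equiv), DMF, 50 °C, 24 h; then 70 °C, 2 h
Reagents that add atoms: carbon monoxide, [C-]#[O+]
Why: This is a Pd-catalysed carbonylative annulation of an o-iodophenyl ester, CO and a terminal arylacetylene, the closest known reaction type being the flavone synthesis from o-iodophenyl acetates, alkynes and CO in Et2NH: zerovalent palladium adds to the C–I bond of 6, CO inserts to give an aroyl-palladium species, and coupling with the acetylide of 11 forms C4–C4a and C4–C3, giving ynone 12. Et2NH then cleaves the three acetates as N,N-diethylacetamide and adds to the triple bond to give enaminone 13 (either geometry serves), in which a phenol next to the ketone displaces the amine at C2 by addition–elimination, so ring C closes through the O1–C2 bond in a formal 6-endo mode. Three selectivities are needed: carbonylative over direct coupling (no copper, and the two ortho oxygen substituents favour CO insertion and shield the aroyl-palladium species from the amine), six- over five-membered closure (the enaminone can only give the pyranone, whereas direct 5-exo attack of a phenolate on the ynone would give an aurone), and no cyclisation from ring B (its 2'-oxygen is a MOM ether). Which oxygen closes the ring needs no control, because ring A of 13 is symmetric about the C4a···C7 axis: either flanking phenol becomes O1, the other becomes the hydrogen-bonded 5-OH, and the 7-OH is freed in the same operation. No stereocentre is formed.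

Step 9
Reactants: 14 5,7-dihydroxy-6,8-dimethoxy-2-[4-methoxy-2,5-bis(methoxymethoxy)phenyl]-4H-chromen-4-one
Product: 15 5,7-dihydroxy-2-(2,5-dihydroxy-4-methoxyphenyl)-6,8-dimethoxy-4H-chromen-4-one (target)
Conditions: HCl (2 M in MeOH), Ar, 50 °C, 2 h; degassed work-up
Reagents that add atoms: none
Why: Acid-catalysed acetal exchange with methanol should remove both MOM groups as dimethoxymethane (and methanolyse any aryl acetate left from step 8) under conditions too mild to open the pyranone or cleave methyl ethers, so the ring B hydroquinone is set free last.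

**Compound list**

1 | 1,3,5-tris(benzyloxy)benzene | C(Oc1cc(OCc2ccccc2)cc(OCc2ccccc2)c1)c1ccccc1 | starting material
2 | 1,3,5-tris(benzyloxy)-2,4-dibromobenzene | Brc1c(OCc2ccccc2)cc(OCc2ccccc2)c(Br)c1OCc1ccccc1 | intermediate
3 | 1,3,5-tris(benzyloxy)-2,4-dimethoxybenzene | COc1c(OCc2ccccc2)cc(OCc2ccccc2)c(OC)c1OCc1ccccc1 | intermediate
4 | 2,4-dimethoxybenzene-1,3,5-triol | COc1c(O)cc(O)c(OC)c1O | intermediate
5 | 2-iodo-4,6-dimethoxybenzene-1,3,5-triol | COc1c(O)c(I)c(O)c(OC)c1O | intermediate
6 | 2-iodo-4,6-dimethoxybenzene-1,3,5-triyl triacetate | COc1c(OC(C)=O)c(I)c(OC(C)=O)c(OC)c1OC(C)=O | intermediate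
7 | 2-methoxybenzene-1,4-diol (methoxyhydroquinone) | COc1cc(O)ccc1O | starting material
8 | 2-methoxy-1,4-bis(methoxymethoxy)benzene | COCOc1ccc(OCOC)c(OC)c1 | intermediate
9 | 1-iodo-4-methoxy-2,5-bis(methoxymethoxy)benzene | COCOc1cc(OC)c(OCOC)cc1I | intermediate
10 | {[4-methoxy-2,5-bis(methoxymethoxy)phenyl]ethynyl}trimethylsilane | COCOc1cc(OC)c(OCOC)cc1C#C[Si](C)(C)C | intermediate
11 | 1-ethynyl-4-methoxy-2,5-bis(methoxymethoxy)benzene | COCOc1cc(OC)c(OCOC)cc1C#C | intermediate
12 | 2-{3-[4-methoxy-2,5-bis(methoxymethoxy)phenyl]prop-2-ynoyl}-4,6-dimethoxybenzene-1,3,5-triyl triacetate | COCOc1cc(OC)c(OCOC)cc1C#CC(=O)c1c(OC(C)=O)c(OC)c(OC(C)=O)c(OC)c1OC(C)=O | intermediate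
13 | (E)-3-(diethylamino)-3-[4-methoxy-2,5-bis(methoxymethoxy)phenyl]-1-(2,4,6-trihydroxy-3,5-dimethoxyphenyl)prop-2-en-1-one | CCN(CC)/C(=C/C(=O)c1c(O)c(OC)c(O)c(OC)c1O)c1cc(OCOC)c(OC)cc1OCOC | intermediate
14 | 5,7-dihydroxy-6,8-dimethoxy-2-[4-methoxy-2,5-bis(methoxymethoxy)phenyl]-4H-chromen-4-one | COCOc1cc(OC)c(OCOC)cc1-c1cc(=O)c2c(O)c(OC)c(O)c(OC)c2o1 | intermediate
15 | 5,7-dihydroxy-2-(2,5-dihydroxy-4-methoxyphenyl)-6,8-dimethoxy-4H-chromen-4-one (achiral) | COc1cc(O)c(-c2cc(=O)c3c(O)c(OC)c(O)c(OC)c3o2)cc1O | target

**Step count and risks**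

Total step count: 9. Longest linear sequence: 6 (steps 1, 2, 3, 4, 8, 9); the ring B branch (steps 5 to 7) joins at step 8.

Steps most likely to fail:

1. Step 8. The aroyl-palladium species may be captured by the amine to give a diethylamide, coupling may occur without CO uptake, or closure may take the five-membered course. The fallback builds the pyranone by the classical diketone route, setting out from 4 and 9 and coming back at 14. Houben–Hoesch acetylation of 4 (MeCN, ZnCl2, HCl gas, Et2O, 0 °C; then H2O, 90 °C) would give 1-(2,4,6-trihydroxy-3,5-dimethoxyphenyl)ethan-1-one F1. Iodine–magnesium exchange on 9 (i-PrMgCl·LiCl, THF, −20 °C) and quenching with methyl chloroformate would give methyl 4-methoxy-2,5-bis(methoxymethoxy)benzoate F2. Claisen condensation of the lithium polyanion of F1 with F2 (LiN(SiMe3)2, 5 equiv, THF, −78 °C to rt) would give 1-[4-methoxy-2,5-bis(methoxymethoxy)phenyl]-3-(2,4,6-trihydroxy-3,5-dimethoxyphenyl)propane-1,3-dione F3. Buffered cyclodehydration (AcOH, NaOAc, 80 °C) would close ring C to 14; the symmetry of ring A again makes the direction of closure irrelevant.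

2. Step 4. The free triol may be degraded oxidatively by the iodinating agent or by air, or iodine may be lost on handling. The fallback places the iodine before the phenols are unmasked, setting out from 3 and coming back at 6. Iodination of 3 at its only ring C–H (NIS, CF3CO2H cat., MeCN, 0 °C) would give 1,3,5-tris(benzyloxy)-2-iodo-4,6-dimethoxybenzene F4. Lewis-acid debenzylation (BCl3, pentamethylbenzene, CH2Cl2, −78 °C) would then give 5 without hydrogen, which would endanger the C–I bond, and the crude 5 would be acetylated at once (Ac2O, pyridine, DMAP) to 6.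

3. Step 2. The crowded C–Br bonds may be hydrodebrominated, or methoxide may attack the benzyl ethers at 110 °C. The fallback makes the two C–O bonds by organolithium chemistry and ordinary O-methylation, setting out from 2 and coming back at 3. Bromine–lithium exchange on 2 (n-BuLi, 1.05 equiv, THF, −78 °C), borylation (B(OMe)3) and oxidation (H2O2, NaOH) would give 2,4,6-tris(benzyloxy)-3-bromophenol F5. Methylation (MeI, K2CO3, acetone) would give 1,3,5-tris(benzyloxy)-2-bromo-4-methoxybenzene F6. The same exchange, borylation and oxidation would give 2,4,6-tris(benzyloxy)-3-methoxyphenol F7, and a second methylation would give 3.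

**Further compounds**

F1 | step 8 | 1-(2,4,6-trihydroxy-3,5-dimethoxyphenyl)ethan-1-one | CC(=O)c1c(O)c(OC)c(O)c(OC)c1O
F2 | step 8 | methyl 4-methoxy-2,5-bis(methoxymethoxy)benzoate | COCOc1cc(OC)c(OCOC)cc1C(=O)OC
F3 | step 8 | 1-[4-methoxy-2,5-bis(methoxymethoxy)phenyl]-3-(2,4,6-trihydroxy-3,5-dimethoxyphenyl)propane-1,3-dione | COCOc1cc(OC)c(OCOC)cc1C(=O)CC(=O)c1c(O)c(OC)c(O)c(OC)c1O
F4 | step 4 | 1,3,5-tris(benzyloxy)-2-iodo-4,6-dimethoxybenzene | COc1c(OCc2ccccc2)c(I)c(OCc2ccccc2)c(OC)c1OCc1ccccc1
F5 | step 2 | 2,4,6-tris(benzyloxy)-3-bromophenol | Oc1c(OCc2ccccc2)cc(OCc2ccccc2)c(Br)c1OCc1ccccc1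
F6 | step 2 | 1,3,5-tris(benzyloxy)-2-bromo-4-methoxybenzene | COc1c(OCc2ccccc2)cc(OCc2ccccc2)c(Br)c1OCc1ccccc1
F7 | step 2 | 2,4,6-tris(benzyloxy)-3-methoxyphenol | COc1c(OCc2ccccc2)cc(OCc2ccccc2)c(O)c1OCc1ccccc1
A1 | direct plan | diosmetin, 5,7-dihydroxy-2-(3-hydroxy-4-methoxyphenyl)-4H-chromen-4-one | COc1ccc(cc1O)-c2cc(=O)c3c(O)cc(O)cc3o2
A2 | direct plan | 6,8-dibromodiosmetin, 6,8-dibromo-5,7-dihydroxy-2-(3-hydroxy-4-methoxyphenyl)-4H-chromen-4-one | COc1ccc(cc1O)-c2cc(=O)c3c(O)c(Br)c(O)c(Br)c3o2
A3 | direct plan | acerosin, 5,7-dihydroxy-2-(3-hydroxy-4-methoxyphenyl)-6,8-dimethoxy-4H-chromen-4-one | COc1ccc(cc1O)-c2cc(=O)c3c(O)c(OC)c(O)c(OC)c3o2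
A4 | direct plan | potassium 2-(5,7-dihydroxy-6,8-dimethoxy-4-oxo-4H-chromen-2-yl)-4-hydroxy-5-methoxyphenyl sulfate | COc1cc(OS(=O)(=O)[O-])c(cc1O)-c2cc(=O)c3c(O)c(OC)c(O)c(OC)c3o2.[K+]
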